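## Analysis of the target

The target (22) is a monocyclic C10 tetrahalide. Its cyclohexane ring (C1–C6) carries a (Z)-2-bromoethylidene group at C1 (side chain C1′, C2′), chlorine at C2 and C6, a gem-dimethyl carbon at C3 and bromine at C4; C5 is the only ring methylene. The three stereocentres are all S: the two chlorines are cis to each other, the C4 bromine is trans to both, and the CH2Br arm of the alkene points towards C2. No oxygen or other handle remains, and three of the four halides are allylic (two secondary chlorides, one primary bromide). The molecule is therefore prone to SN2′ exchange, ionisation and elimination, and tolerates neither strong base nor halide-rich Lewis acids late in a route. The hardest region is C2–C3–C4: both halogen-bearing carbons are neopentyl, so neither C–X bond can be made by displacement, and C4 must be set as one enantiomer beside an achiral quaternary carbon. A second difficulty is the cis-2,6-dichloride across the Z alkene, where A(1,3) strain pushes the C2 chlorine axial, so the C6 chlorine has to enter syn-axial to it. The plan rests on the C3/C4 pair: bromine on C4 beside a carbon with two methyls can come from electrophilic bromine adding to a C3=C4 alkene that carries one methyl, with the second methyl shifting from C2 as C2 becomes a carbonyl.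

## Retrosynthetic reasoning

The primary allylic bromide is the most labile group and is cut first: C2′–Br goes back to allylic alcohol 21, and 21 to its silyl ether 20. This keeps C2′ as a protected oxygen through all the chemistry at C2 and C6.

The C6–Cl bond is cut next, to allylic alcohol 19 with the opposite configuration at C6. Displacement with inversion is feasible here because C6 is allylic and not neopentyl. Alcohol 19 comes from enone 18 by a reagent-controlled hydride delivery, so the C6 configuration does not depend on the substrate's own facial bias.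

The C1=C1′ alkene of 18 is disconnected to aldol 17 by adding water across it. A syn-elimination from the anti aldol places the CH2O arm on the C2 side, which is the geometry the target needs.

In 17 the C2–Cl and C1–C1′ bonds are cut together, giving enone 14 and aldehyde 15. Chloride can reach the neopentyl C2 only by conjugate addition, and that addition generates titanium enolate 16 specifically at C1, so no regiochemical choice between C1 and C5 arises.

Enone 14 has its carbonyl at C6, whereas the rearrangement below delivers a carbonyl at C2. The transposition is planned through allylic alcohol 13, silyl ether 12 and enol triflate 11 back to ketone 9. C3 is quaternary, so 9 can enolise only towards C1, and reductive removal of the triflate avoids a cation at C2 that could contract the ring. The C6 oxygen of 9 is oxidised away once it has passed its chirality to C4.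

The key disconnection cuts the C4–Br bond and one C3–CH3 bond of 9, returning the methyl to C2. This leads to tertiary allylic alcohol 7 and the bromine source 8. It forms the neopentyl bromide by electrophilic attack on an alkene, builds the quaternary carbon in the same event, and sets C4 stereospecifically.

Carbinol 7 is cut at its C2–CH3 bond to enone 5 and methyllithium 6. Enone 5 goes back through alcohol 4 and acetate 3 to (R)-carvone 1, whose isopropenyl group is exchanged for oxygen with retention via hydroperoxide 2.

## Alternatives that were turned down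

Alternative 1: The disconnection removes both the C2–Cl and C2′–Br bonds of bromo ketone A2 and leads to the 2-vinyl enone A1. Forward, TiCl4 would add chloride to C2 of A1, and the titanium dienolate would be brominated by 8 at its far terminus C2′, creating the C1=C1′ alkene as well.
- For: two carbon–halogen bonds and the alkene form in one flask, and no oxygen or protecting group is needed at C2′. On step count it is clearly stronger than the chosen endgame, saving the aldol dehydration, the desilylation and the last bromination.
- Against: metal dienolates usually take electrophiles at the α-carbon (C1), and nothing in A1 enforces γ-attack. A2 is at once a γ-bromo enone and an SN2′-active allylic chloride, yet must still survive ketone reduction and chlorination at C6. A1 is a 2-vinyl enone liable to Diels–Alder dimerisation, and making it needs α-functionalisation and cross-coupling of a base-sensitive β-bromo ketone.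
- Comparison: it offers nothing for the C3/C4 unit. The chosen strategy gives a stereospecific origin for the C4 bromide and makes the most fragile halide last.

Alternative 2: The disconnection cuts C2–Cl and C1–C1′ of aldol A3, which is the same compound as 17, back to enone 14 and aldehyde 15. Forward, TiCl4 adds chloride to C2 and the enolate adds to the aldehyde through C1.
- For: the enolate forms only at C1, the neopentyl chloride comes from conjugate addition, and the C2 configuration follows from the C4 bromide. As a single reaction it is as strong as anything in the chosen route, which uses it unchanged as step 10.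
- Against: as a strategy it puts its weight where the target is least demanding. Enone 14 holds the one stereocentre that cannot be made by displacement. The obvious access, reversible conjugate addition of HBr to the achiral dienone, gives racemate.
- Comparison: step economy after 14 is the same. The chosen strategy spends its key step on the C3/C4 problem that this alternative leaves open.

Alternative 3: The disconnection cuts the C6–Cl and C2′–O bonds of allylic acetate A5 and leads to diene A4. Forward, Pd(OAc)2 with benzoquinone, LiCl and LiOAc in acetic acid would add acetate to C2′, form a π-allyl complex over C1′–C1–C6 and let chloride attack C6.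
- For: the C6–Cl bond forms without displacement at a hindered allylic carbon and without a C6 ketone or alcohol. On this point it is stronger than the chosen route, whose steps 12 and 13 are among its least secure.
- Against: the C2 chloride of A4 is allylic to the diene and can be ionised by the zerovalent palladium of the catalytic cycle. Regiochemistry, the syn or anti π-allyl geometry that decides Z or E, and the face taken by palladium are not fixed by the substrate. A4 would need an enol triflate and vinyl coupling next to a β-chloride.
- Comparison: the C3/C4 unit is again untouched. The chosen strategy offers a chiral-pool solution for C4 and conventional, separately controllable steps at C6.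

Key step: step 5

Remark: atom labels C1–C6, C1′ and C2′ are those of the target for every intermediate, and 17 is assumed to form as the anti aldol (its two extra centres vanish in step 11).

## Route

Step 1
Reactants: 1 (R)-carvone
Product: 3 (1R)-4-methyl-5-oxocyclohex-3-en-1-yl acetate, via methoxy hydroperoxide 2 (not isolated)
Conditions: O3, CH2Cl2/MeOH, −78 °C; then Ac2O, Et3N, DMAP (cat.), −78 °C → rt
Reagents that add atoms: ozone, [O-][O+]=O; methanol, CO
Why: Ozonolysis then Criegee rearrangement: the electron-rich isopropenyl alkene is cleaved in preference to the enone and methanol traps the carbonyl oxide as 2. Acylation of the hydroperoxide makes the ring carbon migrate to oxygen with retention, so the stereocentre of 1 becomes the C6–O centre unchanged.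

Step 2
Reactants: 3 (1R)-4-methyl-5-oxocyclohex-3-en-1-yl acetate
Product: 4 (5R)-5-hydroxy-2-methylcyclohex-2-en-1-one
Conditions: K2CO3 (cat.), MeOH, 0 °C
Reagents that add atoms: none
Why: Transesterification of the acetate; the low temperature and catalytic base are chosen to avoid β-elimination of the β-hydroxy ketone towards a phenol.

Step 3
Reactants: 4 (5R)-5-hydroxy-2-methylcyclohex-2-en-1-one
Product: 5 (5R)-5-[(tert-butyldimethylsilyl)oxy]-2-methylcyclohex-2-en-1-one
Conditions: TBSCl, imidazole, DMF, 0 °C → rt
Reagents that add atoms: tert-butyldimethylsilyl chloride, CC(C)(C)[Si](C)(C)Cl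
Why: Standard silylation of a secondary alcohol; the silyl ether survives organolithium, bromonium and enolate chemistry and is removed by fluoride in step 8.

Step 4
Reactants: 5 (5R)-5-[(tert-butyldimethylsilyl)oxy]-2-methylcyclohex-2-en-1-one; 6 methyllithium
Product: 7 (1R,5R)-5-[(tert-butyldimethylsilyl)oxy]-1,2-dimethylcyclohex-2-en-1-ol
Conditions: MeLi, Et2O, −78 °C; then H2O
Reagents that add atoms: none
Why: 1,2-Addition of an organolithium to an enone. Axial attack on the half-chair with the silyloxy group equatorial puts the new methyl trans to the silyloxy group and the hydroxyl cis to it, as in additions to 5-substituted cyclohexenones, which sets the C2 carbinol centre.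

Step 5
Reactants: 7 (1R,5R)-5-[(tert-butyldimethylsilyl)oxy]-1,2-dimethylcyclohex-2-en-1-ol; 8 N-bromosuccinimide
Product: 9 (3S,5S)-3-bromo-5-[(tert-butyldimethylsilyl)oxy]-2,2-dimethylcyclohexan-1-one
Conditions: NBS, CH2Cl2, −40 → 0 °C, dark
Reagents that add atoms: none
Why: Proposed new method: 8 transfers Br+ to the C3=C4 alkene of 7 on the face syn to the pseudo-equatorial hydroxyl, which is also the face away from the pseudo-axial C2 methyl; the bromonium ion opens at the tertiary C3, the C2 methyl, antiperiplanar to the breaking C3–Br bond, shifts to C3, and the hydroxyl oxygen becomes the C2 carbonyl with loss of its proton to succinimide anion. The closest known reaction type is the N-bromosuccinimide-triggered semipinacol rearrangement of tertiary allylic alcohols, established for ring-expanding alkyl and for aryl migration but not for a methyl shift on a cyclohexenyl carbinol. No ring is closed. The one new stereocentre, C4, is fixed by the stereospecific anti relationship between bromine and the migrating methyl, and so by the carbinol configuration that step 4 derived from the C6 silyloxy centre. The step needs bromine syn to OH, Markovnikov opening at C3, and methyl rather than ring-bond migration. The half-chair with equatorial silyloxy group puts the methyl, not the C2–C1 ring bond, parallel to the developing p-orbital, so ring contraction is stereoelectronically poor. In the productive bromonium ion, oxygen and bromine are on the same face, so epoxide closure cannot occur from it. Proton loss to an allylic bromide is the main competitor, and a non-basic, non-nucleophilic medium at low temperature is chosen against it.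

Step 6
Reactants: 9 (3S,5S)-3-bromo-5-[(tert-butyldimethylsilyl)oxy]-2,2-dimethylcyclohexan-1-one
Product: 11 (3R,5S)-5-bromo-3-[(tert-butyldimethylsilyl)oxy]-6,6-dimethylcyclohex-1-en-1-yl trifluoromethanesulfonate, via lithium enolate 10 (not isolated)
Conditions: LiN(SiMe3)2, THF, −78 °C; then 2-[N,N-bis(trifluoromethylsulfonyl)amino]-5-chloropyridine, −78 → −40 °C
Reagents that add atoms: 2-[N,N-bis(trifluoromethylsulfonyl)amino]-5-chloropyridine, O=S(=O)(N(c1ccc(Cl)cn1)S(=O)(=O)C(F)(F)F)C(F)(F)F
Why: Kinetic enolisation and O-triflation; C3 is quaternary, so the enolate can form only towards C1. The lithium counter-ion, −78 °C and the equatorial silyloxy group (poor overlap with the enolate π system) hold back β-elimination, and the equatorial bromide has no antiperiplanar hydrogen for E2.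

Step 7
Reactants: 11 (3R,5S)-5-bromo-3-[(tert-butyldimethylsilyl)oxy]-6,6-dimethylcyclohex-1-en-1-yl trifluoromethanesulfonate
Product: 12 {[(1R,5S)-5-bromo-4,4-dimethylcyclohex-2-en-1-yl]oxy}(tert-butyl)dimethylsilane
Conditions: Pd(OAc)2 (5 mol%), PPh3 (10 mol%), HCO2H, n-Bu3N, DMF, 60 °C
Reagents that add atoms: none
Why: Palladium-catalysed formate reduction of an enol triflate: oxidative addition to zerovalent palladium formed in situ, formate exchange, decarboxylation and reductive elimination. The unactivated secondary bromide and the allylic silyl ether are inert, and no cation arises at C2, so the retropinacol ring contraction that threatens dehydration of a 2,2-dimethylcyclohexanol cannot occur.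

Step 8
Reactants: 12 {[(1R,5S)-5-bromo-4,4-dimethylcyclohex-2-en-1-yl]oxy}(tert-butyl)dimethylsilane
Product: 13 (1R,5S)-5-bromo-4,4-dimethylcyclohex-2-en-1-ol
Conditions: HF·pyridine, pyridine, THF, 0 °C → rt
Reagents that add atoms: none
Why: Fluoride-mediated cleavage of the silyl ether under buffered, weakly acidic conditions that neither eliminate the bromide nor ionise the allylic alcohol.

Step 9
Reactants: 13 (1R,5S)-5-bromo-4,4-dimethylcyclohex-2-en-1-ol
Product: 14 (5S)-5-bromo-4,4-dimethylcyclohex-2-en-1-one
Conditions: Dess–Martin periodinane, CH2Cl2, 0 °C → rt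
Reagents that add atoms: none
Why: Oxidation of a secondary allylic alcohol with a hypervalent iodine reagent under non-basic conditions, so the β-bromo ketone is not dehydrobrominated. The C6 centre is removed on purpose, having relayed its chirality to C4.

Step 10
Reactants: 14 (5S)-5-bromo-4,4-dimethylcyclohex-2-en-1-one; 15 (tert-butyldimethylsilyloxy)acetaldehyde
Product: 17 (2R,3S,5S)-5-bromo-2-[(1S)-2-[(tert-butyldimethylsilyl)oxy]-1-hydroxyethyl]-3-chloro-4,4-dimethylcyclohexan-1-one, via trichlorotitanium enolate 16 (not isolated)
Conditions: TiCl4 (1.3 equiv), CH2Cl2, −78 °C; then 15, −78 → −40 °C; pH 7 buffer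
Reagents that add atoms: titanium tetrachloride, Cl[Ti](Cl)(Cl)Cl
Why: Three-component chloro-aldol (halo-aldol) reaction: chloride adds axially to C2 of the enone half-chair that has the C4 bromine equatorial, so the chlorine ends trans to bromine, and this gives 16 specifically at C1. Enolate 16 adds to the aldehyde anti to the new chlorine through a closed Zimmerman–Traxler transition state, giving the anti aldol whose C1 and C1′ centres are transient.

Step 11
Reactants: 17 (2R,3S,5S)-5-bromo-2-[(1S)-2-[(tert-butyldimethylsilyl)oxy]-1-hydroxyethyl]-3-chloro-4,4-dimethylcyclohexan-1-one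
Product: 18 (2Z,3S,5S)-5-bromo-2-{2-[(tert-butyldimethylsilyl)oxy]ethylidene}-3-chloro-4,4-dimethylcyclohexan-1-one
Conditions: Burgess reagent (MeO2CN(−)SO2N(+)Et3), THF, 0 °C → rt
Reagents that add atoms: none
Why: Burgess dehydration: the sulfamate ester of the C1′ hydroxyl removes the acidic C1 proton intramolecularly in a syn-elimination, so no free base meets the β-chloro and β-bromo ketone. Syn loss of water from the anti aldol places the CH2O arm cis to C2, which is also the thermodynamically preferred geometry with the arm away from the carbonyl.

Step 12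
Reactants: 18 (2Z,3S,5S)-5-bromo-2-{2-[(tert-butyldimethylsilyl)oxy]ethylidene}-3-chloro-4,4-dimethylcyclohexan-1-one
Product: 19 (1R,2Z,3S,5S)-5-bromo-2-{2-[(tert-butyldimethylsilyl)oxy]ethylidene}-3-chloro-4,4-dimethylcyclohexan-1-ol
Conditions: (S)-2-methyl-CBS-oxazaborolidine [(3aS)-1-methyl-3,3-diphenyltetrahydro-1H,3H-pyrrolo[1,2-c][1,3,2]oxazaborole] (0.3 equiv), catecholborane, toluene, −78 °C
Reagents that add atoms: none
Why: Corey–Bakshi–Shibata reduction of an α-substituted enone: the alkylidene-bearing C1 acts as the large group and the C5 methylene as the small one. The (S)-catalyst therefore delivers hydride to the face that gives the (R)-alcohol, with OH trans to the C2 chlorine, independently of substrate bias and without conjugate reduction.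

Step 13
Reactants: 19 (1R,2Z,3S,5S)-5-bromo-2-{2-[(tert-butyldimethylsilyl)oxy]ethylidene}-3-chloro-4,4-dimethylcyclohexan-1-ol
Product: 20 tert-butyl{(2Z)-2-[(2S,4S,6S)-4-bromo-2,6-dichloro-3,3-dimethylcyclohexylidene]ethoxy}dimethylsilane
Conditions: PPh3, hexachloroacetone, CH2Cl2, −20 → 0 °C
Reagents that add atoms: hexachloroacetone, ClC(Cl)(Cl)C(=O)C(Cl)(Cl)Cl
Why: Appel-type chlorination through an alkoxyphosphonium ion: SN2 displacement with inversion puts the C6 chlorine cis to the C2 chlorine. This reagent pair is known to convert secondary allylic alcohols without allylic transposition.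

Step 14
Reactants: 20 tert-butyl{(2Z)-2-[(2S,4S,6S)-4-bromo-2,6-dichloro-3,3-dimethylcyclohexylidene]ethoxy}dimethylsilane
Product: 21 (2Z)-2-[(2S,4S,6S)-4-bromo-2,6-dichloro-3,3-dimethylcyclohexylidene]ethan-1-ol
Conditions: HF·pyridine, pyridine, THF, 0 °C
Reagents that add atoms: none
Why: Cleavage of a primary allylic silyl ether by buffered HF, which is neither basic nor a source of nucleophilic halide, so the two secondary allylic chlorides are left alone.

Step 15
Reactants: 21 (2Z)-2-[(2S,4S,6S)-4-bromo-2,6-dichloro-3,3-dimethylcyclohexylidene]ethan-1-ol
Product: 22 (1Z,2S,4S,6S)-4-bromo-1-(2-bromoethylidene)-2,6-dichloro-3,3-dimethylcyclohexane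
Conditions: CBr4, PPh3, CH2Cl2, −20 → 0 °C
Reagents that add atoms: carbon tetrabromide, BrC(Br)(Br)Br
Why: Appel bromination by SN2 at the primary allylic carbon; SN2′ attack at the fully substituted C1 is disfavoured. The near-neutral medium with little free bromide should leave the secondary allylic chlorides unexchanged.

## Compound list

1 | (R)-carvone, (5R)-2-methyl-5-(prop-1-en-2-yl)cyclohex-2-en-1-one | CC1=CC[C@@H](C(C)=C)CC1=O | starting material
2 | (5R)-5-(1-hydroperoxy-1-methoxyethyl)-2-methylcyclohex-2-en-1-one (both epimers at the peroxy carbon) | CC1=CC[C@@H](C(C)(OC)OO)CC1=O | intermediate (not isolated)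
3 | (1R)-4-methyl-5-oxocyclohex-3-en-1-yl acetate | CC1=CC[C@@H](OC(C)=O)CC1=O | intermediate
4 | (5R)-5-hydroxy-2-methylcyclohex-2-en-1-one | CC1=CC[C@@H](O)CC1=O | intermediate
5 | (5R)-5-[(tert-butyldimethylsilyl)oxy]-2-methylcyclohex-2-en-1-one | CC1=CC[C@@H](O[Si](C)(C)C(C)(C)C)CC1=O | intermediate
6 | methyllithium | [Li]C | starting material
7 | (1R,5R)-5-[(tert-butyldimethylsilyl)oxy]-1,2-dimethylcyclohex-2-en-1-ol | CC1=CC[C@@H](O[Si](C)(C)C(C)(C)C)C[C@@]1(C)O | intermediate
8 | N-bromosuccinimide | O=C1CCC(=O)N1Br | starting material
9 | (3S,5S)-3-bromo-5-[(tert-butyldimethylsilyl)oxy]-2,2-dimethylcyclohexan-1-one | CC1(C)[C@@H](Br)C[C@@H](O[Si](C)(C)C(C)(C)C)CC1=O | intermediate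
10 | lithium (3R,5S)-5-bromo-3-[(tert-butyldimethylsilyl)oxy]-6,6-dimethylcyclohex-1-en-1-olate | CC1(C)[C@@H](Br)C[C@@H](O[Si](C)(C)C(C)(C)C)C=C1O[Li] | intermediate (not isolated)
11 | (3R,5S)-5-bromo-3-[(tert-butyldimethylsilyl)oxy]-6,6-dimethylcyclohex-1-en-1-yl trifluoromethanesulfonate | CC1(C)[C@@H](Br)C[C@@H](O[Si](C)(C)C(C)(C)C)C=C1OS(=O)(=O)C(F)(F)F | intermediate
12 | {[(1R,5S)-5-bromo-4,4-dimethylcyclohex-2-en-1-yl]oxy}(tert-butyl)dimethylsilane | CC1(C)[C@@H](Br)C[C@@H](O[Si](C)(C)C(C)(C)C)C=C1 | intermediate
13 | (1R,5S)-5-bromo-4,4-dimethylcyclohex-2-en-1-ol | CC1(C)[C@@H](Br)C[C@@H](O)C=C1 | intermediate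
14 | (5S)-5-bromo-4,4-dimethylcyclohex-2-en-1-one | CC1(C)[C@@H](Br)CC(=O)C=C1 | intermediate
15 | (tert-butyldimethylsilyloxy)acetaldehyde | O=CCO[Si](C)(C)C(C)(C)C | starting material
16 | trichloro{[(3S,5S)-5-bromo-3-chloro-4,4-dimethylcyclohex-1-en-1-yl]oxy}titanium | CC1(C)[C@@H](Br)CC(O[Ti](Cl)(Cl)Cl)=C[C@@H]1Cl | intermediate (not isolated)
17 | (2R,3S,5S)-5-bromo-2-[(1S)-2-[(tert-butyldimethylsilyl)oxy]-1-hydroxyethyl]-3-chloro-4,4-dimethylcyclohexan-1-one | CC1(C)[C@@H](Br)CC(=O)[C@@H]([C@H](O)CO[Si](C)(C)C(C)(C)C)[C@@H]1Cl | intermediate
18 | (2Z,3S,5S)-5-bromo-2-{2-[(tert-butyldimethylsilyl)oxy]ethylidene}-3-chloro-4,4-dimethylcyclohexan-1-one | CC1(C)[C@@H](Br)CC(=O)/C(=C/CO[Si](C)(C)C(C)(C)C)[C@@H]1Cl | intermediate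
19 | (1R,2Z,3S,5S)-5-bromo-2-{2-[(tert-butyldimethylsilyl)oxy]ethylidene}-3-chloro-4,4-dimethylcyclohexan-1-ol | CC1(C)[C@@H](Br)C[C@@H](O)/C(=C/CO[Si](C)(C)C(C)(C)C)[C@@H]1Cl | intermediate
20 | tert-butyl{(2Z)-2-[(2S,4S,6S)-4-bromo-2,6-dichloro-3,3-dimethylcyclohexylidene]ethoxy}dimethylsilane | CC1(C)[C@@H](Br)C[C@H](Cl)/C(=C/CO[Si](C)(C)C(C)(C)C)[C@@H]1Cl | intermediate
21 | (2Z)-2-[(2S,4S,6S)-4-bromo-2,6-dichloro-3,3-dimethylcyclohexylidene]ethan-1-ol | CC1(C)[C@@H](Br)C[C@H](Cl)/C(=C/CO)[C@@H]1Cl | intermediate
22 | (1Z,2S,4S,6S)-4-bromo-1-(2-bromoethylidene)-2,6-dichloro-3,3-dimethylcyclohexane | CC1(C)[C@@H](Br)C[C@H](Cl)/C(=C/CBr)[C@@H]1Cl | target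

## Step count and least certain steps

Total: 15 steps. Longest linear sequence: 15 steps (1 → 22).

**Step 5 (key step, proposed new method).** The most likely failure is that the bromonium ion loses a proton to give an allylic bromide faster than the methyl shifts, because methyl migrates poorly and no ring strain is released. Bromination anti to the hydroxyl would lead to a bromo epoxide instead. The fallback separates bromination from migration using known reactions. It sets out from 7: addition of Br2 in CH2Cl2 at −78 °C should give the trans-dibromide (1R,2S,3S,5S)-2,3-dibromo-5-[(tert-butyldimethylsilyl)oxy]-1,2-dimethylcyclohexan-1-ol F1, which can be purified from its diastereomer. AgOTf with 2,6-di-tert-butyl-4-methylpyridine in CH2Cl2 then abstracts the tertiary C3 bromide with assistance from the C4 bromine. This is a silver-promoted semipinacol rearrangement of a β-halo tertiary alcohol, run without base or nucleophile, and it returns to the route at 9.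

**Step 10.** Chloride addition to the neopentyl C2 may be too unfavourable, so that Lewis-acid damage to the silyloxy aldehyde or loss of HBr from 14 wins. The fallback attaches the side chain first and the chloride second. It sets out from 14: α-iodination (I2, pyridine, CH2Cl2) should give (5S)-5-bromo-2-iodo-4,4-dimethylcyclohex-2-en-1-one F2. Coupling with 15 under CrCl2 and catalytic NiCl2 in DMF (Nozaki–Hiyama–Kishi) gives (5S)-5-bromo-2-{2-[(tert-butyldimethylsilyl)oxy]-1-hydroxyethyl}-4,4-dimethylcyclohex-2-en-1-one F3 as carbinol epimers. SOCl2 in Et2O converts F3 by allylic transposition, chloride entering at the enone β-carbon C2 and oxygen leaving from C1′. This comes back to the route at 18 and bypasses 17.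

**Step 11.** Stepwise enolisation at C1 or C5 may expel chloride or bromide (E1cB) instead of water, or a mixed aldol diastereomer ratio may erode the alkene geometry. The fallback removes every base. It sets out from 14 and 15: the aldol is run as in step 10, but a second equivalent of TiCl4 is added and the mixture warmed to 0 °C before quenching. The titanium aldolate then loses its oxygen by Lewis-acid ionisation, as acyclic chloro-aldols do when they give α-(chloromethyl) enones. The route is rejoined at 18 and no new compound is formed.

**Step 13.** The backside trajectory at C6 is axial and passes the axial C2 chlorine, so chloride may attack C1′ (SN2′) or the alkoxyphosphonium ion may ionise, giving allylic transposition or loss of stereochemical fidelity. The fallback replaces in-situ phosphorus activation by a discrete sulfonate. It sets out from 19: MsCl and Et3N in CH2Cl2 at −30 °C should give (1R,2Z,3S,5S)-5-bromo-2-{2-[(tert-butyldimethylsilyl)oxy]ethylidene}-3-chloro-4,4-dimethylcyclohexyl methanesulfonate F4. Without purification, F4 is displaced by LiCl in DMF at 0 °C, where a high concentration of poorly solvated chloride favours direct SN2, and the route is rejoined at 20.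

**Step 12.** The substrate's own bias (hydride anti to the axial C2 chlorine) may override the catalyst and give mainly the C6 epimer. The fallback accepts that epimer and inverts it. It sets out from 18: reduction with the (R)-catalyst, now matched, should give (1S,2Z,3S,5S)-5-bromo-2-{2-[(tert-butyldimethylsilyl)oxy]ethylidene}-3-chloro-4,4-dimethylcyclohexan-1-ol F5. Mitsunobu reaction with benzoic acid (PPh3, diisopropyl azodicarboxylate) inverts C6 by equatorial attack on an axial leaving group, giving (1R,2Z,3S,5S)-5-bromo-2-{2-[(tert-butyldimethylsilyl)oxy]ethylidene}-3-chloro-4,4-dimethylcyclohexyl benzoate F6. i-Bu2AlH in CH2Cl2 at −78 °C cleaves the ester and returns to the route at 19.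

**Step 6.** Enolate 10 may expel the β-silyloxy group before it is triflated. The fallback avoids any enolate. It sets out from 9: NaBH4 in MeOH should give, by axial attack, (1R,3S,5S)-3-bromo-5-[(tert-butyldimethylsilyl)oxy]-2,2-dimethylcyclohexan-1-ol F7. NaH, CS2 and MeI convert it into O-[(1R,3S,5S)-3-bromo-5-[(tert-butyldimethylsilyl)oxy]-2,2-dimethylcyclohexyl] S-methyl carbonodithioate F8. Chugaev pyrolysis of F8 is a concerted syn-elimination that can only go towards C1 and involves no cation, and it rejoins the route at 12.

## Further compounds

F1 | step 5 | (1R,2S,3S,5S)-2,3-dibromo-5-[(tert-butyldimethylsilyl)oxy]-1,2-dimethylcyclohexan-1-ol | C[C@@]1(Br)[C@@H](Br)C[C@@H](O[Si](C)(C)C(C)(C)C)C[C@@]1(C)O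
F2 | step 10 | (5S)-5-bromo-2-iodo-4,4-dimethylcyclohex-2-en-1-one | CC1(C)[C@@H](Br)CC(=O)C(I)=C1
F3 | step 10 | (5S)-5-bromo-2-{2-[(tert-butyldimethylsilyl)oxy]-1-hydroxyethyl}-4,4-dimethylcyclohex-2-en-1-one (both carbinol epimers) | CC1(C)[C@@H](Br)CC(=O)C(C(O)CO[Si](C)(C)C(C)(C)C)=C1
F0 | step 11 | none | none
F4 | step 13 | (1R,2Z,3S,5S)-5-bromo-2-{2-[(tert-butyldimethylsilyl)oxy]ethylidene}-3-chloro-4,4-dimethylcyclohexyl methanesulfonate | CC1(C)[C@@H](Br)C[C@@H](OS(C)(=O)=O)/C(=C/CO[Si](C)(C)C(C)(C)C)[C@@H]1Cl
F5 | step 12 | (1S,2Z,3S,5S)-5-bromo-2-{2-[(tert-butyldimethylsilyl)oxy]ethylidene}-3-chloro-4,4-dimethylcyclohexan-1-ol | CC1(C)[C@@H](Br)C[C@H](O)/C(=C/CO[Si](C)(C)C(C)(C)C)[C@@H]1Cl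
F6 | step 12 | (1R,2Z,3S,5S)-5-bromo-2-{2-[(tert-butyldimethylsilyl)oxy]ethylidene}-3-chloro-4,4-dimethylcyclohexyl benzoate | CC1(C)[C@@H](Br)C[C@@H](OC(=O)c2ccccc2)/C(=C/CO[Si](C)(C)C(C)(C)C)[C@@H]1Cl
F7 | step 6 | (1R,3S,5S)-3-bromo-5-[(tert-butyldimethylsilyl)oxy]-2,2-dimethylcyclohexan-1-ol | CC1(C)[C@@H](Br)C[C@@H](O[Si](C)(C)C(C)(C)C)C[C@H]1O
F8 | step 6 | O-[(1R,3S,5S)-3-bromo-5-[(tert-butyldimethylsilyl)oxy]-2,2-dimethylcyclohexyl] S-methyl carbonodithioate | CC1(C)[C@@H](Br)C[C@@H](O[Si](C)(C)C(C)(C)C)C[C@H]1OC(=S)SC
A1 | alternative 1 | (5S)-5-bromo-2-ethenyl-4,4-dimethylcyclohex-2-en-1-one | CC1(C)[C@@H](Br)CC(=O)C(C=C)=C1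
A2 | alternative 1 | (2Z,3S,5S)-5-bromo-2-(2-bromoethylidene)-3-chloro-4,4-dimethylcyclohexan-1-one | CC1(C)[C@@H](Br)CC(=O)/C(=C/CBr)[C@@H]1Cl
A3 | alternative 2 | (2R,3S,5S)-5-bromo-2-[(1S)-2-[(tert-butyldimethylsilyl)oxy]-1-hydroxyethyl]-3-chloro-4,4-dimethylcyclohexan-1-one | CC1(C)[C@@H](Br)CC(=O)[C@@H]([C@H](O)CO[Si](C)(C)C(C)(C)C)[C@@H]1Cl
A4 | alternative 3 | (3S,5S)-5-bromo-3-chloro-2-ethenyl-4,4-dimethylcyclohex-1-ene | CC1(C)[C@@H](Br)CC=C(C=C)[C@@H]1Cl
A5 | alternative 3 | (2Z)-2-[(2S,4S,6S)-4-bromo-2,6-dichloro-3,3-dimethylcyclohexylidene]ethyl acetate | CC1(C)[C@@H](Br)C[C@H](Cl)/C(=C/COC(C)=O)[C@@H]1Cl
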